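**Retrosynthetic overview**
1. Target 13 ⇒ acid 10 + (S)-glycidyl acetate 12: the carboxylate opens the epoxide at its CH2 terminus; the glycerol centre comes from (R)-glycidol.
2. Acid 10 ⇒ acyclic (3R)-trienoic acid 7: one chiral-acid-initiated cation–olefin bicyclization of the complete C20 chain sets C5/C10 and ends by proton loss to the C8=C9 alkene.
3. Acid 7 ⇒ homofarnesyl Grignard 6 + (R)-β-butyrolactone 5: SN2 opening with inversion installs C13 and the free acid.
4. Bromide 4 ⇒ (E)-geranylacetone 1 + cyclopropylmagnesium bromide 2 (cyclopropylcarbinyl→homoallyl rearrangement); the geometry of this new alkene is irrelevant because both its carbons end in the C8=C9 alkene.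
5. Ring order: no ring before step 4; ring A (C4–C5 bond) then ring B (C9–C10 bond) form in that single operation.

Assumption: the SMILES is read as 5R,10R (trans-decalin, labdane numbering), 13R and glycerol 2R; isomerically pure (E)-geranylacetone and (R)-β-butyrolactone and (R)-glycidol of ≥98% ee are bought.

**Route**

Step 1
Reactants: 1 (E)-geranylacetone; 2 cyclopropylmagnesium bromide
Product: 3 (5E)-2-cyclopropyl-6,10-dimethylundeca-5,9-dien-2-ol (racemic carbinol)
Conditions: THF, 0 °C → rt; then H2O
Reagents that add atoms: none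
Why: Grignard 1,2-addition to the methyl ketone; the carbinol centre is made racemic on purpose because it becomes sp2 in step 2, and the 5E alkene (future C5=C10) is untouched.

Step 2
Reactants: 3 (5E)-2-cyclopropyl-6,10-dimethylundeca-5,9-dien-2-ol
Product: 4 (7E)-1-bromo-4,8,12-trimethyltrideca-3,7,11-triene (homofarnesyl bromide; 3E:3Z about 3:1, used as the mixture)
Conditions: 48% aq. HBr, 0 °C, 15 min
Reagents that add atoms: hydrogen bromide, Br
Why: Julia olefin synthesis (cyclopropylcarbinyl-to-homoallyl rearrangement): ionisation of the tertiary carbinol and bromide attack on a ring CH2 give the homoallylic bromide, and the roughly 3:1 E:Z outcome is tolerated because both carbons of this alkene end as the C8=C9 alkene of the target.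

Step 3
Reactants: 4 homofarnesyl bromide; 5 (R)-β-butyrolactone
Product: 7 (3R,10E)-3,7,11,15-tetramethylhexadeca-6,10,14-trienoic acid, via homofarnesylmagnesium bromide 6 (not isolated)
Conditions: Mg, THF, rt; then 5, CuI (copper iodide, 5 mol %), THF–Me2S, −30 → 0 °C; then aq. HCl
Reagents that add atoms: none
Why: Grignard formation, then copper-catalysed SN2 opening of the β-lactone at its β-carbon (alkyl–oxygen cleavage) with inversion, which turns the 4R lactone centre into the 3R methyl-bearing centre (C13 of the target) and gives the free acid directly.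

Step 4
Reactants: 7 (3R,10E)-3,7,11,15-tetramethylhexadeca-6,10,14-trienoic acid (6E/6Z mixture)
Product: 10 (5R,10R,13R)-labd-8-en-15-oic acid, via labd-8(17)-ene acid isomer 8 (not isolated), via labd-7-ene acid isomer 9 (not isolated)
Conditions: confined chiral imidodiphosphorimidate (IDPi) Brønsted acid, 5 mol % (two 3,3'-diaryl-BINOL phosphorus units bridged by nitrogen, N-triflyl groups on phosphorus; using the enantiomer of the catalyst that gives 5R,10R), (CF3)3COH, 0 °C → 25 °C; AgNO3–silica chromatography
Reagents that add atoms: none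
Why: Proposed new method: the confined chiral acid protonates the terminal isopropylidene in its pocket and a chair–chair cation–olefin bicyclization (Stork–Eschenmoser anti additions across the 10E alkene) closes ring A and then ring B in one event, fixing the trans ring fusion as 5R,10R by catalyst control (C13 is a remote spectator); the C8 cation has no internal nucleophile (the acid could only form an 8-membered lactone), so it ends by proton loss, and since the same acid re-protonates the 8(17)-ene and 7-ene isomers 8 and 9 back to the C8 cation the material is expected to drain to the tetrasubstituted C8=C9 alkene, which also erases the 6E/6Z and C9 information; the closest known reactions are the IDPi-catalysed bicyclization of homofarnesol to ambrox and the acid-mediated isomerisation of labd-8(17)-enes to labd-8-enes.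

Step 5
Reactants: 11 (R)-glycidol
Product: 12 (S)-glycidyl acetate
Conditions: Ac2O, Et3N, DMAP (cat.), CH2Cl2, 0 °C
Reagents that add atoms: acetic anhydride, CC(=O)OC(C)=O
Why: DMAP-catalysed O-acetylation of the primary alcohol; the epoxide and its stereocentre are untouched, and the descriptor changes from R to S only through the CIP priorities.

Step 6
Reactants: 10 (5R,10R,13R)-labd-8-en-15-oic acid; 12 (S)-glycidyl acetate
Product: 13 (2R)-3-(acetyloxy)-2-hydroxypropyl (3R)-3-methyl-5-[(4aR,8aR)-2,5,5,8a-tetramethyl-3,4,4a,5,6,7,8,8a-octahydronaphthalen-1-yl]pentanoate (target)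
Conditions: [(S,S)-N,N'-bis(3,5-di-tert-butylsalicylidene)-1,2-cyclohexanediaminato]cobalt, C36H52CoN2O2 (3 mol %; divalent cobalt precatalyst, oxidised by air in the flask to the active trivalent cobalt carboxylate), iPr2NEt, tert-butyl methyl ether, air, 0 °C → rt
Reagents that add atoms: none
Why: Jacobsen-type cobalt–salen-catalysed opening of a terminal epoxide by a carboxylic acid: the carboxylate of 10 attacks the unsubstituted epoxide carbon, so the glycerol C2–O bond is never broken and its configuration (2R in 13) is retained, while the near-neutral conditions limit 1,3→1,2 acyl migration and leave the tetrasubstituted alkene alone.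

**Compound list**
1 | (E)-geranylacetone, (5E)-6,10-dimethylundeca-5,9-dien-2-one | CC(=O)CC/C=C(\C)CCC=C(C)C | starting material
2 | cyclopropylmagnesium bromide (THF solution) | Br[Mg]C1CC1 | starting material
3 | (5E)-2-cyclopropyl-6,10-dimethylundeca-5,9-dien-2-ol (racemic at C2) | CC(O)(C1CC1)CC/C=C(\C)CCC=C(C)C | intermediate
4 | (7E)-1-bromo-4,8,12-trimethyltrideca-3,7,11-triene, homofarnesyl bromide (3E:3Z about 3:1; C3=C4 geometry left open in the SMILES) | BrCCC=C(C)CC/C=C(\C)CCC=C(C)C | intermediate
5 | (R)-β-butyrolactone, (4R)-4-methyloxetan-2-one | C[C@@H]1CC(=O)O1 | starting material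
6 | homofarnesylmagnesium bromide (same E/Z mixture) | Br[Mg]CCC=C(C)CC/C=C(\C)CCC=C(C)C | intermediate (not isolated)
7 | (3R,10E)-3,7,11,15-tetramethylhexadeca-6,10,14-trienoic acid (6E:6Z about 3:1; C6=C7 geometry left open) | OC(=O)C[C@H](C)CCC=C(C)CC/C=C(\C)CCC=C(C)C | intermediate
8 | (5R,10R,13R)-labd-8(17)-en-15-oic acid (9R from 6E-7, 9S from 6Z-7; C9 left open) | CC1(CCC[C@@]2([C@@H]1CCC(=C)C2CC[C@@H](C)CC(=O)O)C)C | intermediate (not isolated)
9 | (5R,10R,13R)-labd-7-en-15-oic acid (9R from 6E-7, 9S from 6Z-7; C9 left open) | CC1(CCC[C@@]2([C@@H]1CC=C(C)C2CC[C@@H](C)CC(=O)O)C)C | intermediate (not isolated)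
10 | (5R,10R,13R)-labd-8-en-15-oic acid, (3R)-3-methyl-5-[(4aR,8aR)-2,5,5,8a-tetramethyl-3,4,4a,5,6,7,8,8a-octahydronaphthalen-1-yl]pentanoic acid | OC(=O)C[C@H](C)CCC1=C(C)CC[C@@H]2C(C)(C)CCC[C@@]12C | intermediate
11 | (R)-glycidol, [(2R)-oxiran-2-yl]methanol | OC[C@@H]1CO1 | starting material
12 | (S)-glycidyl acetate, [(2S)-oxiran-2-yl]methyl acetate | CC(=O)OC[C@@H]1CO1 | intermediate
13 | (2R)-3-(acetyloxy)-2-hydroxypropyl (3R)-3-methyl-5-[(4aR,8aR)-2,5,5,8a-tetramethyl-3,4,4a,5,6,7,8,8a-octahydronaphthalen-1-yl]pentanoate | CC(=O)OC[C@@H](O)COC(=O)C[C@H](C)CCC1=C(C)CC[C@@H]2C(C)(C)CCC[C@@]12C | target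

**Count**
Total steps: 6. Longest linear sequence: 5 (steps 1, 2, 3, 4, 6); step 5 is a one-step side branch.

**Three steps most likely to fail**

Step 4 (highest risk). The bicyclization may stop at monocyclic material or end at the 7-ene/8(17)-ene without draining to 10. Facial selectivity may be lower than for hydroxyl-terminated substrates, in which case the minor 5S,10S,13R diastereomer has to be removed by preparative HPLC or by crystallising the dicyclohexylammonium salt of 10. The 6Z part of 7 may lag, and prolonged acid could trigger hydride or methyl shifts. Fallback: set out from 7 and split the task into a reagent-controlled kinetic cyclization and a separate thermodynamic double-bond shift. Acid 7 is treated with a stoichiometric chiral Lewis-acid-assisted Brønsted acid, the SnCl4 complex of (S)-2-(2-fluorobenzyloxy)-2'-hydroxy-1,1'-binaphthyl (antipode of the reagent that gives the natural 5S,10S series), in toluene at −78 °C. The kinetic mixture of 8 and 9 is isolated and, in a second operation, heated with catalytic hydriodic acid (HI) in benzene at 80 °C, which moves the double bond into the tetrasubstituted position and arrives at 10. This fallback makes no compound outside the list (F0).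

Step 2. Aqueous HBr may hydrobrominate or cyclise the two other trisubstituted alkenes, and carrying the 3Z quarter of 4 relies on step 4 converging. Fallback: set out from 1 and build the new alkene by carbometalation instead of rearrangement. Kinetic enolisation of 1 (LiN(iPr)2, THF, −78 °C) and trapping with ClP(O)(OEt)2 gives the enol phosphate diethyl (5E)-6,10-dimethylundeca-1,5,9-trien-2-yl phosphate F1. More LiN(iPr)2 eliminates it to the terminal alkyne (5E)-6,10-dimethylundeca-5,9-dien-1-yne F2. Zirconium-catalysed methylalumination (Al(CH3)3, (C5H5)2ZrCl2, ClCH2CH2Cl, rt) gives the alkenylalane dimethyl[(1E,5E)-2,6,10-trimethylundeca-1,5,9-trien-1-yl]alumane F3. Its n-BuLi ate complex opens ethylene oxide to (3E,7E)-4,8,12-trimethyltrideca-3,7,11-trien-1-ol (homofarnesol) F4. CBr4/PPh3 in CH2Cl2 then gives 4 as the single 3E isomer, where the route is rejoined; 6 and 7 then become single isomers too.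

Step 6. The free secondary hydroxyl of 13 invites 1,3→1,2 acyl migration (amine base, silica), and some attack at the internal epoxide carbon or epoxide oligomerisation is possible. Fallback: set out from 10 and use a protected glycerol instead of an epoxide. Steglich esterification (DCC, DMAP, CH2Cl2) of 10 with bought (S)-solketal (CC1(C)OC[C@@H](O1)CO) gives the acetonide ester [(4R)-2,2-dimethyl-1,3-dioxolan-4-yl]methyl (3R)-3-methyl-5-[(4aR,8aR)-2,5,5,8a-tetramethyl-3,4,4a,5,6,7,8,8a-octahydronaphthalen-1-yl]pentanoate F5. Acidic ion-exchange resin in wet methanol at rt removes the acetonide and gives the monoacylglycerol (2R)-2,3-dihydroxypropyl (3R)-3-methyl-5-[(4aR,8aR)-2,5,5,8a-tetramethyl-3,4,4a,5,6,7,8,8a-octahydronaphthalen-1-yl]pentanoate F6. Lipase-catalysed acetylation of the primary hydroxyl only (immobilised Candida antarctica lipase B, vinyl acetate, tert-butyl methyl ether, rt) then arrives at 13.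

**Further compounds**
F0 | step 4 | none | none
F1 | step 2 | diethyl (5E)-6,10-dimethylundeca-1,5,9-trien-2-yl phosphate | C=C(OP(=O)(OCC)OCC)CC/C=C(\C)CCC=C(C)C
F2 | step 2 | (5E)-6,10-dimethylundeca-5,9-dien-1-yne | C#CCC/C=C(\C)CCC=C(C)C
F3 | step 2 | dimethyl[(1E,5E)-2,6,10-trimethylundeca-1,5,9-trien-1-yl]alumane | C[Al](C)/C=C(\C)CC/C=C(\C)CCC=C(C)C
F4 | step 2 | (3E,7E)-4,8,12-trimethyltrideca-3,7,11-trien-1-ol (homofarnesol) | OCC/C=C(\C)CC/C=C(\C)CCC=C(C)C
F5 | step 6 | [(4R)-2,2-dimethyl-1,3-dioxolan-4-yl]methyl (3R)-3-methyl-5-[(4aR,8aR)-2,5,5,8a-tetramethyl-3,4,4a,5,6,7,8,8a-octahydronaphthalen-1-yl]pentanoate | CC1(C)OC[C@@H](O1)COC(=O)C[C@H](C)CCC1=C(C)CC[C@@H]2C(C)(C)CCC[C@@]12C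
F6 | step 6 | (2R)-2,3-dihydroxypropyl (3R)-3-methyl-5-[(4aR,8aR)-2,5,5,8a-tetramethyl-3,4,4a,5,6,7,8,8a-octahydronaphthalen-1-yl]pentanoate | OC[C@@H](O)COC(=O)C[C@H](C)CCC1=C(C)CC[C@@H]2C(C)(C)CCC[C@@]12C
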